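**Retrosynthetic overview**
1. The target (15) is opened at two bonds in one operation: ring A at C4–C5 (acylketene C-acylation) and ring B at C1–C8 (cationic enol–alkene closure). This leads back to the acyclic branched diketo-dioxinone 12. In the forward direction ring B closes first and ring A second, in the same flask.
2. 12 comes from C1–C9 C-acylation of keto-dioxinone 10 (C1–C4, C10, isopropyl) by acid 7 (C5–C9, prenyl, exocyclic methylene, homogeranyl chain).
3. 10 comes from 2,2,6-trimethyl-1,3-dioxin-4-one 8 and isobutyryl chloride 9.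
4. 7 comes from geranylated limonene diol 3 by glycol cleavage, Wittig olefination and haloform degradation. C7 is the limonene stereocentre.
5. 3 comes from limonene-1,2-diol 1 and geranyl bromide 2 by allylic metalation of the isopropenyl methyl group.

Assumption: (1S,2S,4R)-limonene-1,2-diol is bought as such (it is also one aqueous-acid hydrolysis from bulk (+)-limonene oxide); atom labels follow the usual bicyclic numbering (C1 acyl-bearing bridgehead, C2–C4 enolised diketone, C5 CH bridgehead, C6 CH2, C7 prenyl carbon, C8 quaternary carbon, C9 bridge ketone, C10 isobutyryl C=O).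

Step 1
Reactants: 1 (1S,2S,4R)-limonene-1,2-diol; 2 geranyl bromide
Product: 3 (1S,2S,4R)-4-[(5E)-6,10-dimethylundeca-1,5,9-trien-2-yl]-1-methylcyclohexane-1,2-diol
Conditions: n-BuLi (3.3 equiv), TMEDA (3.3 equiv), hexane, 0 °C to 23 °C, 16 h; then 2 (1.1 equiv), THF, −78 °C to 23 °C; H2O quench
Reagents that add atoms: none
Why: Allylic metalation then SN2 allyl–allyl alkylation: after both hydroxyls have become lithium alkoxides the n-BuLi/TMEDA complex removes a proton from the isopropenyl methyl group (the kinetically most acidic C–H, as in limonene itself) to give a symmetrical 2-substituted allyllithium that displaces the primary bromide of 2 without touching its E alkene, while the ring stereocentres, among them the future C7, are spectators.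

Step 2
Reactants: 3 geranylated limonene diol
Product: 4 (3R)-3-[(5E)-6,10-dimethylundeca-1,5,9-trien-2-yl]-6-oxoheptanal
Conditions: NaIO4 (1.5 equiv), THF/H2O 2:1, 23 °C, 2 h
Reagents that add atoms: none
Why: Malaprade glycol cleavage: NaIO4 reacts only through the cyclic periodate ester of the vicinal diol, so all four alkenes survive and the ring opens to a CH2CHO arm and a CH2CH2C(O)CH3 arm on the untouched stereocentre, which is beta or gamma to the new carbonyls and cannot epimerise.

Step 3
Reactants: 4 keto aldehyde; 5 isopropyltriphenylphosphonium iodide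
Product: 6 (5R)-5-[(5E)-6,10-dimethylundeca-1,5,9-trien-2-yl]-8-methylnon-7-en-2-one
Conditions: 5 (1.05 equiv), n-BuLi (1.0 equiv), THF, 0 °C; then 4, −78 °C to 0 °C
Reagents that add atoms: none
Why: Wittig olefination: one equivalent of the non-stabilised isopropylidene ylide attacks the aldehyde far faster than the methyl ketone at low temperature and turns the CH2CHO arm into the prenyl group, no stereocentre or alkene geometry being created.

Step 4
Reactants: 6 methyl ketone
Product: 7 (4R)-4-[(5E)-6,10-dimethylundeca-1,5,9-trien-2-yl]-7-methyloct-6-enoic acid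
Conditions: NaOBr (preformed from Br2 and excess aq. NaOH at 0 °C), dioxane/H2O, 0 °C, 3 h; Na2SO3 wash; then aq. HCl to pH 3
Reagents that add atoms: sodium hydroxide, [Na+].[OH-]
Why: Haloform reaction: preformed cold alkaline hypobromite tribrominates only the enolisable methyl group and hydroxide then cleaves off bromoform, a degradation long used on geranylacetone-type polyene methyl ketones because hypobromite ion in excess base does not add to isolated alkenes, so C9 emerges as the carboxyl carbon and C7 is untouched.

Step 5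
Reactants: 8 2,2,6-trimethyl-4H-1,3-dioxin-4-one; 9 isobutyryl chloride
Product: 10 2,2-dimethyl-6-(3-methyl-2-oxobutyl)-4H-1,3-dioxin-4-one
Conditions: 8 (2.2 equiv), LiN(i-Pr)2 (2.2 equiv), THF, −78 °C; then 9 (1.0 equiv), −78 °C to −20 °C; aq. NH4Cl
Reagents that add atoms: none
Why: Vinylogous crossed Claisen acylation: the lithium dienolate of 8 reacts with the acid chloride at its gamma carbon (the future C1) and the second equivalent of dienolate takes up the more acidic proton of the product, which stops over-acylation, no stereocentre being formed.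

Step 6
Reactants: 7 acid; 10 keto-dioxinone
Product: 12 6-{(8R)-8-[(5E)-6,10-dimethylundeca-1,5,9-trien-2-yl]-2,11-dimethyl-3,5-dioxododec-10-en-4-yl}-2,2-dimethyl-4H-1,3-dioxin-4-one, via acid chloride 11 (not isolated)
Conditions: 7, 1-chloro-N,N,2-trimethylprop-1-en-1-amine (1.1 equiv), CH2Cl2, 0 °C, 1 h; then 10 (1.1 equiv), MgCl2 (2 equiv), pyridine (2.5 equiv), CH2Cl2, 0 °C to 23 °C
Reagents that add atoms: none
Why: Neutral acid chloride formation with the chloroenamine (no HCl that could add to the alkenes) followed by magnesium-chelate soft enolisation and C-acylation of the active methylene of 10 (Rathke-type acylation, the standard entry to diketo-dioxinones) joins C1 to C9, and since the product is fully enolised at C1 only the C7 centre is defined.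

Step 7
Reactants: 12 branched diketo-dioxinone
Product: 15 target, via ring-B ketone 13 (not isolated), via acylketene 14 (not isolated)
Conditions: HCO2H (neat, 0.02 M), 23 °C, 12 h; strip HCO2H (PhMe azeotrope, below 30 °C); then PhMe (0.005 M), Et3N (0.1 equiv), 110 °C, 2 h
Reagents that add atoms: none
Why: Proposed new method: in neat formic acid the 1,1-disubstituted alkene is protonated at its CH2 terminus (which becomes the C8 methyl) while the hydrogen-bonded enol of the 2-alkenyl-1,3-diketone attacks the developing tertiary C8 cation through carbon in a six-membered chair (6-enolendo-exo-trig) in which the chiral-pool C7 prenyl group and the long C8 chain sit equatorial (rotamer with C7–H eclipsing the C8–chain bond, allylic 1,2-strain), the new methyl sits axial, the chelated isobutyryl group stays in the enol plane and ends equatorial and the dioxinone is forced axial, so C1 and C8 are set from C7 while O-alkylation, formate capture and alkene isomers remain reversible feeder equilibria; heating then causes retro-[4+2] loss of acetone and the axial acylketene is C-acylated by the only ring enol available (C9/C5) across the 1,3-diaxial gap, which fixes C5 by the geometry of the bridge and ends in the non-reverting vinylogous acid; the closest known reaction types are the biomimetic formic acid cationic cyclisation of lavandulyl-type side chains onto hindered beta-dicarbonyl carbons of dearomatised acylphloroglucinols and the dioxinone thermolysis/acylketene trapping used for polyketide ring closure (a ketene version of the Dieckmann condensation).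

**Compound list**
1 | (1S,2S,4R)-limonene-1,2-diol | CC(=C)[C@@H]1CC[C@]([C@H](C1)O)(C)O | starting material
2 | geranyl bromide, (2E)-1-bromo-3,7-dimethylocta-2,6-diene | CC(C)=CCC/C(C)=C/CBr | starting material
3 | (1S,2S,4R)-4-[(5E)-6,10-dimethylundeca-1,5,9-trien-2-yl]-1-methylcyclohexane-1,2-diol | CC(C)=CCC/C(C)=C/CCC(=C)[C@@H]1CC[C@]([C@H](C1)O)(C)O | intermediate
4 | (3R)-3-[(5E)-6,10-dimethylundeca-1,5,9-trien-2-yl]-6-oxoheptanal | CC(C)=CCC/C(C)=C/CCC(=C)[C@@H](CC=O)CCC(C)=O | intermediate
5 | isopropyltriphenylphosphonium iodide | CC(C)[P+](c1ccccc1)(c1ccccc1)c1ccccc1.[I-] | starting material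
6 | (5R)-5-[(5E)-6,10-dimethylundeca-1,5,9-trien-2-yl]-8-methylnon-7-en-2-one | CC(C)=CCC/C(C)=C/CCC(=C)[C@@H](CC=C(C)C)CCC(C)=O | intermediate
7 | (4R)-4-[(5E)-6,10-dimethylundeca-1,5,9-trien-2-yl]-7-methyloct-6-enoic acid | CC(C)=CCC/C(C)=C/CCC(=C)[C@@H](CC=C(C)C)CCC(=O)O | intermediate
8 | 2,2,6-trimethyl-4H-1,3-dioxin-4-one | CC1=CC(=O)OC(C)(C)O1 | starting material
9 | isobutyryl chloride | CC(C)C(=O)Cl | starting material
10 | 2,2-dimethyl-6-(3-methyl-2-oxobutyl)-4H-1,3-dioxin-4-one | CC(C)C(=O)CC1=CC(=O)OC(C)(C)O1 | intermediate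
11 | (4R)-4-[(5E)-6,10-dimethylundeca-1,5,9-trien-2-yl]-7-methyloct-6-enoyl chloride (not isolated) | CC(C)=CCC/C(C)=C/CCC(=C)[C@@H](CC=C(C)C)CCC(=O)Cl | intermediate
12 | 6-{(8R)-8-[(5E)-6,10-dimethylundeca-1,5,9-trien-2-yl]-2,11-dimethyl-3,5-dioxododec-10-en-4-yl}-2,2-dimethyl-4H-1,3-dioxin-4-one (C4 of the dodecene chain = C1, enolised and configurationally labile) | CC(C)=CCC/C(C)=C/CCC(=C)[C@@H](CC=C(C)C)CCC(=O)C(C(=O)C(C)C)C1=CC(=O)OC(C)(C)O1 | intermediate
13 | (2R,3R,4R)-2-(2,2-dimethyl-4-oxo-4H-1,3-dioxin-6-yl)-3-[(3E)-4,8-dimethylnona-3,7-dienyl]-3-methyl-4-(3-methylbut-2-enyl)-2-(2-methylpropanoyl)cyclohexan-1-one (not isolated) | CC(C)=CCC/C(C)=C/CC[C@]1(C)[C@@H](CC=C(C)C)CCC(=O)[C@]1(C(=O)C(C)C)C2=CC(=O)OC(C)(C)O2 | intermediate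
14 | acylketene from 13 by loss of acetone: same ring B and same configuration, C1 carries C(=O)CH=C=O in place of the dioxinone (not isolated) | CC(C)=CCC/C(C)=C/CC[C@]1(C)[C@@H](CC=C(C)C)CCC(=O)[C@]1(C(=O)C(C)C)C(=O)C=C=O | intermediate
15 | (1R,5R,7S,8R)-8-[(3E)-4,8-dimethylnona-3,7-dienyl]-4-hydroxy-8-methyl-7-(3-methylbut-2-enyl)-1-(2-methylpropanoyl)bicyclo[3.3.1]non-3-ene-2,9-dione | CC(C)=CCC/C(C)=C/CC[C@]1(C)[C@@H](CC=C(C)C)C[C@H]2C(=O)[C@]1(C(=O)C(C)C)C(=O)C=C2O | target

**Total step count:** 7. **Longest linear sequence:** 6 (steps 1, 2, 3, 4, 6, 7).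

**Three steps most likely to fail**

Step 7 carries the most risk, for four reasons:
- The C1–C8 bond joins two fully substituted carbons.
- The methyl/chain discrimination at C8 may be only moderate, in which case the C8 epimer has to be removed by chromatography.
- Proton loss from C7 of the cation would erode the optical purity.
- The distal diene can be protonated.

The fallback sets out from 6 and comes back at 15. Crossed Claisen condensation of 6 with methyl isobutyrate (KOt-Bu, THF, 50 °C) gives the beta-diketone (8R)-8-[(5E)-6,10-dimethylundeca-1,5,9-trien-2-yl]-2,11-dimethyldodec-10-ene-3,5-dione F1. Its unsubstituted C1 enol is a much better carbon nucleophile. Formic acid closes ring B alone to give (3R,4R)-3-[(3E)-4,8-dimethylnona-3,7-dienyl]-3-methyl-4-(3-methylbut-2-enyl)-2-(2-methylpropanoyl)cyclohexan-1-one F2, in which C1 stays epimerisable and the C8 epimers can be separated at a simple stage. Malonyl dichloride then bridges C1 and C5 in an Effenberger-type annulation (CH2Cl2, −10 °C, then aq. KOH with BnEt3NCl) to give 15.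

Step 1 may stall because the dilithium alkoxide aggregates and resists the third deprotonation. The fallback sets out from 1 and comes back at 3. The diol is masked (Et3SiOTf, 2,6-lutidine) as (1S,2S,4R)-1-methyl-4-(prop-1-en-2-yl)-1,2-bis(triethylsilyloxy)cyclohexane F3, which behaves like limonene itself. One equivalent of n-BuLi/TMEDA and then 2 give (1S,2S,4R)-4-[(5E)-6,10-dimethylundeca-1,5,9-trien-2-yl]-1-methyl-1,2-bis(triethylsilyloxy)cyclohexane F4. Bu4NF then returns 3.

Step 6 may give O-acylation, or loss of an acyl group, with the large acid chloride. The fallback sets out from 7 (through 11) and 8 and comes back at 12, with the two acylations run in the opposite order. The lithium dienolate of 8 is acylated by 11 to give the linear keto-dioxinone 6-{(5R)-5-[(5E)-6,10-dimethylundeca-1,5,9-trien-2-yl]-8-methyl-2-oxonon-7-enyl}-2,2-dimethyl-4H-1,3-dioxin-4-one F5. The small electrophile 9 is then put on its active methylene (MgCl2, pyridine) to give 12.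

Further compounds
F1 | step 7 | (8R)-8-[(5E)-6,10-dimethylundeca-1,5,9-trien-2-yl]-2,11-dimethyldodec-10-ene-3,5-dione | CC(C)=CCC/C(C)=C/CCC(=C)[C@@H](CC=C(C)C)CCC(=O)CC(=O)C(C)C
F2 | step 7 | (3R,4R)-3-[(3E)-4,8-dimethylnona-3,7-dienyl]-3-methyl-4-(3-methylbut-2-enyl)-2-(2-methylpropanoyl)cyclohexan-1-one | CC(C)=CCC/C(C)=C/CC[C@]1(C)[C@@H](CC=C(C)C)CCC(=O)C1C(=O)C(C)C
F3 | step 1 | (1S,2S,4R)-1-methyl-4-(prop-1-en-2-yl)-1,2-bis(triethylsilyloxy)cyclohexane | CC(=C)[C@@H]1CC[C@]([C@H](C1)O[Si](CC)(CC)CC)(C)O[Si](CC)(CC)CC
F4 | step 1 | (1S,2S,4R)-4-[(5E)-6,10-dimethylundeca-1,5,9-trien-2-yl]-1-methyl-1,2-bis(triethylsilyloxy)cyclohexane | CC(C)=CCC/C(C)=C/CCC(=C)[C@@H]1CC[C@]([C@H](C1)O[Si](CC)(CC)CC)(C)O[Si](CC)(CC)CC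
F5 | step 6 | 6-{(5R)-5-[(5E)-6,10-dimethylundeca-1,5,9-trien-2-yl]-8-methyl-2-oxonon-7-enyl}-2,2-dimethyl-4H-1,3-dioxin-4-one | CC(C)=CCC/C(C)=C/CCC(=C)[C@@H](CC=C(C)C)CCC(=O)CC1=CC(=O)OC(C)(C)O1
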